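## Retrosynthetic overview

1. Target 15 ⇐ 14 (desilylation) ⇐ 13 (ring A ketone reduction sets the equatorial 3-OH).
2. 13 ⇐ 11 + CH2O: C-4 is rebuilt by aldol addition of a regiospecific C-3/C-4 enolate anti to the C-10 methyl, which inverts C-4 relative to andrographolide. 11 ⇐ β-keto acid 9 (decarboxylative chlorination) ⇐ 3,19-diol 7.
3. 7 ⇐ 5 (TBS on 12-OH, acetonide off).
4. Key step: 5 ⇐ 2 by a [3,3]-sigmatropic shift of the C-14 allyl perrhenate. It forms the C-12–O bond, moves the alkene into the lactone ring and relays C-14 (S) to C-12 (R).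
5. Rings: none is built. Rings A and B and the lactone ring are bought intact in andrographolide 1; C-5, C-9 and C-10 are kept, C-14 is relayed to C-12, and C-4 and C-3 are reset under control of the C-10 methyl.

Assumption: the SMILES is read literally, i.e. as the C-4 epimer (hydroxymethyl equatorial, trans to the C-10 methyl) of natural (12R)-14-deoxy-12-hydroxyandrographolide; labdane numbering is used and TBS = tert-butyldimethylsilyl.

## Route

Step 1
Reactants: 1 andrographolide
Product: 2 andrographolide 3,19-acetonide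
Conditions: Me2C(OMe)2, pyridinium p-toluenesulfonate (cat.), CH2Cl2/acetone, 40 °C
Reagents that add atoms: 2,2-dimethoxypropane, COC(C)(C)OC
Why: Acid-catalysed transacetalisation closes the six-membered acetonide only on the cis 3-OH/19-OH pair, leaving the allylic 14-OH free and touching no stereocentre.

Step 2
Reactants: 2 andrographolide 3,19-acetonide
Product: 5 (12R)-14-deoxy-12-hydroxyandrographolide 3,19-acetonide, via C-14 allyl perrhenate 3 (not isolated), via C-12 allyl perrhenate 4 (not isolated)
Conditions: Ph3SiOReO3 (5 mol %), 4 Å MS, CH2Cl2, 0 °C → rt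
Reagents that add atoms: none
Why: Rhenium-oxo-catalysed allylic 1,3-transposition, a suprafacial [3,3]-sigmatropic shift of the allyl perrhenate, delivers oxygen to C-12 on the face it leaves at C-14, which with the 12E alkene and 14S gives 12R, and the equilibrium favours the endocyclic butenolide.

Step 3
Reactants: 5 (12R)-14-deoxy-12-hydroxyandrographolide 3,19-acetonide
Product: 7 (12R)-12-O-TBS-14-deoxy-12-hydroxyandrographolide, via 12-O-TBS acetonide 6 (not isolated)
Conditions: TBSCl, imidazole, 4-(dimethylamino)pyridine (cat.), DMF, rt; then AcOH/H2O 7:3, rt, 1 h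
Reagents that add atoms: tert-butyldimethylsilyl chloride, CC(C)(C)[Si](C)(C)Cl
Why: Silylation of the only free hydroxyl is followed by selective acetal hydrolysis, since a secondary TBS ether survives the aqueous acetic acid that cleaves the acetonide, freeing the 3,19-diol.

Step 4
Reactants: 7 (12R)-12-O-TBS-14-deoxy-12-hydroxyandrographolide
Product: 8 (12R)-12-O-TBS-14-deoxy-3-oxoandrographolid-19-al
Conditions: Dess–Martin periodinane (3 equiv), CH2Cl2, 0 °C → rt
Reagents that add atoms: none
Why: Dess–Martin oxidation takes the secondary and the neopentyl primary alcohol to a non-enolisable β-keto aldehyde without affecting the alkenes, the lactone or the silyl ether.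

Step 5
Reactants: 8 (12R)-12-O-TBS-14-deoxy-3-oxoandrographolid-19-al
Product: 9 (12R)-12-O-TBS-14-deoxy-3-oxoandrographolid-19-oic acid
Conditions: NaClO2, NaH2PO4, 2-methyl-2-butene, t-BuOH/H2O, 0 °C; cold extractive work-up, used at once
Reagents that add atoms: sodium chlorite, [Na+].[O-]Cl=O
Why: Pinnick oxidation converts the aldehyde chemoselectively to the acid while the alkene scavenger removes hypochlorous acid, and the β-keto acid is kept cold so that it does not decarboxylate early.

Step 6
Reactants: 9 (12R)-12-O-TBS-14-deoxy-3-oxoandrographolid-19-oic acid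
Product: 11 (12R)-12-O-TBS-4-chloro-19-nor-14-deoxy-3-oxoandrographolide, via C-3/C-4 enol 10 (not isolated)
Conditions: NCS (1.1 equiv), Et3N (0.2 equiv), toluene, 0 °C → rt
Reagents that add atoms: N-chlorosuccinimide, O=C1CCC(=O)N1Cl
Why: Decarboxylative chlorination: loss of CO2 from the ammonium β-keto carboxylate releases the C-3/C-4 enol(ate) regiospecifically and NCS chlorinates it at C-4 before it tautomerises; the C-4 configuration of the chloride does not matter because it is erased in the next step.

Step 7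
Reactants: 11 (12R)-12-O-TBS-4-chloro-19-nor-14-deoxy-3-oxoandrographolide
Product: 13 (12R)-12-O-TBS-14-deoxy-12-hydroxy-3-oxo-4-epi-andrographolide, via samarium enolate 12 (not isolated)
Conditions: SmI2 (2.2 equiv), THF, −78 °C; then CH2O (monomer, THF solution, excess), −78 °C; aq. NH4Cl
Reagents that add atoms: formaldehyde, C=O
Why: Samarium Reformatsky-type aldol: two-electron reduction of the α-chloro ketone gives the trivalent samarium enolate regiospecifically, and formaldehyde adds at C-4 anti to the axial C-10 methyl, so the new hydroxymethyl is equatorial and the C-4 methyl axial (C-4 inverted relative to andrographolide).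

Step 8
Reactants: 13 (12R)-12-O-TBS-14-deoxy-12-hydroxy-3-oxo-4-epi-andrographolide
Product: 14 (12R)-12-O-TBS-14-deoxy-12-hydroxy-4-epi-andrographolide
Conditions: NaBH4, CeCl3·7H2O, MeOH/THF, −78 → −40 °C
Reagents that add atoms: none
Why: Luche-type 1,2-reduction: axial hydride attack from the face away from the axial C-4 and C-10 methyls gives the equatorial 3-OH (3R), and the low temperature with CeCl3 keeps the butenolide from conjugate reduction.

Step 9
Reactants: 14 (12R)-12-O-TBS-14-deoxy-12-hydroxy-4-epi-andrographolide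
Product: 15 (12R)-14-deoxy-12-hydroxy-4-epi-andrographolide (target)
Conditions: HF·pyridine, THF/pyridine, 0 °C → rt
Reagents that add atoms: none
Why: Fluoride-mediated desilylation under buffered, non-basic conditions frees the C-12 alcohol without eliminating it or isomerising the butenolide.

## Compound list

1 | andrographolide, (3R,4R,5S,9R,10S,12E,14S) | C=C1CC[C@@H]2[C@](C)(CO)[C@H](O)CC[C@@]2(C)[C@@H]1C/C=C1/C(=O)OC[C@H]1O | starting material
2 | andrographolide 3,19-acetonide (14-OH free) | C=C1CC[C@@H]2[C@](C)(COC(C)(C)O3)[C@H]3CC[C@@]2(C)[C@@H]1C/C=C1/C(=O)OC[C@H]1O | intermediate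
3 | C-14 allyl perrhenate of 2 (14-O-ReO3) | C=C1CC[C@@H]2[C@](C)(COC(C)(C)O3)[C@H]3CC[C@@]2(C)[C@@H]1C/C=C1/C(=O)OC[C@H]1O[Re](=O)(=O)=O | intermediate
4 | C-12 allyl perrhenate (12R, 13(14)-ene butenolide, acetonide) | C=C1CC[C@@H]2[C@](C)(COC(C)(C)O3)[C@H]3CC[C@@]2(C)[C@@H]1C[C@@H](O[Re](=O)(=O)=O)C1=CCOC1=O | intermediate
5 | (12R)-14-deoxy-12-hydroxyandrographolide 3,19-acetonide | C=C1CC[C@@H]2[C@](C)(COC(C)(C)O3)[C@H]3CC[C@@]2(C)[C@@H]1C[C@@H](O)C1=CCOC1=O | intermediate
6 | 12-O-TBS ether of 5 (acetonide still on) | C=C1CC[C@@H]2[C@](C)(COC(C)(C)O3)[C@H]3CC[C@@]2(C)[C@@H]1C[C@@H](O[Si](C)(C)C(C)(C)C)C1=CCOC1=O | intermediate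
7 | (12R)-12-O-TBS-14-deoxy-12-hydroxyandrographolide (3,19-diol; CH2OH axial) | C=C1CC[C@@H]2[C@](C)(CO)[C@H](O)CC[C@@]2(C)[C@@H]1C[C@@H](O[Si](C)(C)C(C)(C)C)C1=CCOC1=O | intermediate
8 | (12R)-12-O-TBS-14-deoxy-3-oxoandrographolid-19-al (β-keto aldehyde) | C=C1CC[C@@H]2[C@](C)(C=O)C(=O)CC[C@@]2(C)[C@@H]1C[C@@H](O[Si](C)(C)C(C)(C)C)C1=CCOC1=O | intermediate
9 | (12R)-12-O-TBS-14-deoxy-3-oxoandrographolid-19-oic acid (β-keto acid) | C=C1CC[C@@H]2[C@](C)(C(=O)O)C(=O)CC[C@@]2(C)[C@@H]1C[C@@H](O[Si](C)(C)C(C)(C)C)C1=CCOC1=O | intermediate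
10 | C-3/C-4 enol of the 19-nor ketone (3-hydroxy-4-methyl-3-ene, 12-O-TBS) | C=C1CC[C@@H]2C(C)=C(O)CC[C@@]2(C)[C@@H]1C[C@@H](O[Si](C)(C)C(C)(C)C)C1=CCOC1=O | intermediate
11 | (12R)-12-O-TBS-4-chloro-19-nor-14-deoxy-3-oxoandrographolide (4-chloro-4-methyl ketone; expected major epimer shown, Cl equatorial) | C=C1CC[C@@H]2[C@@](C)(Cl)C(=O)CC[C@@]2(C)[C@@H]1C[C@@H](O[Si](C)(C)C(C)(C)C)C1=CCOC1=O | intermediate
12 | samarium enolate (C-3 O-SmI2, C-3/C-4 alkene, 12-O-TBS) | C=C1CC[C@@H]2C(C)=C(O[Sm](I)I)CC[C@@]2(C)[C@@H]1C[C@@H](O[Si](C)(C)C(C)(C)C)C1=CCOC1=O | intermediate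
13 | (12R)-12-O-TBS-14-deoxy-12-hydroxy-3-oxo-4-epi-andrographolide (CH2OH equatorial, CH3 axial at C-4) | C=C1CC[C@@H]2[C@@](C)(CO)C(=O)CC[C@@]2(C)[C@@H]1C[C@@H](O[Si](C)(C)C(C)(C)C)C1=CCOC1=O | intermediate
14 | (12R)-12-O-TBS-14-deoxy-12-hydroxy-4-epi-andrographolide (12-O-TBS ether of the target) | C=C1CC[C@@H]2[C@@](C)(CO)[C@H](O)CC[C@@]2(C)[C@@H]1C[C@@H](O[Si](C)(C)C(C)(C)C)C1=CCOC1=O | intermediate
15 | (12R)-14-deoxy-12-hydroxy-4-epi-andrographolide, (3R,4S,5S,9R,10S,12R), CNP0270153.3 | C=C1CC[C@@H]2[C@@](C)(CO)[C@H](O)CC[C@@]2(C)[C@@H]1C[C@@H](O)C1=CCOC1=O | target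

## Step count and risks

Total step count: 9. Longest linear sequence: 9 steps (fully linear from 1).

Steps most likely to fail:

Step 2 (rhenium-oxo [3,3] transposition). It may stall on the electron-poor allyl system, dehydrate to the 11,12-diene, or erode C-12 through ionisation. Fallback, setting out from 2 and returning at 5: acetylate the 14-OH (Ac2O, Et3N, 4-(dimethylamino)pyridine, CH2Cl2, 0 °C) to 14-O-acetylandrographolide 3,19-acetonide F1. Transpose the acetate with Pd(PPh3)4 (zerovalent palladium, 5 mol %, THF, rt) through an η3-allylpalladium acetate; ionisation and acetate return are both anti to the metal, so the face is retained and C-12 is again R, giving (12R)-12-acetoxy-14-deoxyandrographolide 3,19-acetonide F2. Cleave the acetate with K2CO3/MeOH at 0 °C to reach 5.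

Step 6 (decarboxylative chlorination). NCS may also chlorinate the exocyclic alkene or C-15 of the butenolide, and acid 9 is thermally fragile. Fallback, setting out from 9 and returning at 13 (it bypasses 11): an amine-catalysed decarboxylative aldol. Add 9 to Et3N (0.2 equiv) and a large excess of monomeric formaldehyde in THF at 0 °C so that the C-3/C-4 enol released with CO2 is hydroxymethylated directly, again anti to the C-10 methyl. This makes no new compound, but it is less certain than the main step and will not help if the enol simply tautomerises to the 19-nor ketone first.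

Step 7 (samarium Reformatsky with formaldehyde). The enolate may be protonated to the 19-nor ketone, the butenolide may be reduced, or facial selectivity may be modest. Fallback, setting out from 11 and returning at 13: reduce 11 with Zn dust/TMSCl/TMEDA in Et2O to the C-3/C-4 trimethylsilyl enol ether F3, formed regiospecifically. Then run a Lewis-acid Mukaiyama hydroxymethylation with aqueous formaldehyde and Yb(OTf)3 in THF, conditions that leave the lactone and the TBS ether alone.

Further compounds
F1 | step 2 | 14-O-acetylandrographolide 3,19-acetonide | C=C1CC[C@@H]2[C@](C)(COC(C)(C)O3)[C@H]3CC[C@@]2(C)[C@@H]1C/C=C1/C(=O)OC[C@H]1OC(C)=O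
F2 | step 2 | (12R)-12-acetoxy-14-deoxyandrographolide 3,19-acetonide | C=C1CC[C@@H]2[C@](C)(COC(C)(C)O3)[C@H]3CC[C@@]2(C)[C@@H]1C[C@@H](OC(C)=O)C1=CCOC1=O
F0 | step 6 | none | none
F3 | step 7 | C-3/C-4 trimethylsilyl enol ether | C=C1CC[C@@H]2C(C)=C(O[Si](C)(C)C)CC[C@@]2(C)[C@@H]1C[C@@H](O[Si](C)(C)C(C)(C)C)C1=CCOC1=O
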